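**Retrosynthetic overview**

1. The target is read as epicatechin 3-O-gallate-(4β→8)-epicatechin 3-O-gallate-(4β→6)-catechin. The last operations are global hydrogenolysis (19 benzyl ethers and one C8 bromide) and Steglich galloylation of the top 3-OH.
2. Ring C of the top unit (O1–C2–C3–C4–C4a–C8a) and the C4(top)–C8(middle) bond are made together from the trans-2-aryl-2,3-dihydrobenzofuran-3-carbaldehyde 13 and dimer 10. C2 shifts from the ring carbon to the formyl carbon (five- to six-membered ring), and the C4 cation so formed is captured by C8.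
3. Enabling feature: C4 of the top unit is benzylic to ring A, whose O1 and 5-O (ortho) and 7-O (para) stabilise a C4 cation. The neighbouring C3 carries the oxygen, so C3 can start as a formyl carbon outside a five-membered O1–C2–C4–C4a–C8a ring.
4. Aldehyde 13 comes from (+)-catechin by a semipinacol contraction of ring C (six to five; catechin C4 becomes CHO, C2 untouched). Dimer 10 comes from a 3-O-galloyl epicatechin C4 electrophile and C8-brominated catechin, which forces the 4→6 bond.
5. Ring order: rings A, B and C of the bottom and middle units come from the chiral pool; the bottom–middle bond is made next; ring C of the top unit is formed last, in the key step.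

Key step: step 11

Assumption: all three C2 centres are R, as encoded in the SMILES; flavan numbering (O1, C2, C3, C4, C4a, C5–C8, C8a, primed B-ring positions) is used throughout.

**Route**

Step 1
Reactants: 1 (+)-catechin
Product: 2 5,7,3',4'-tetra-O-benzyl-(+)-catechin
Conditions: BnBr (4.4 equiv), K2CO3, DMF, 0 °C to rt
Reagents that add atoms: benzyl bromide, BrCc1ccccc1
Why: Williamson etherification of the four phenols with K2CO3 should leave the secondary 3-OH free, and no stereocenter is touched.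

Step 2
Reactants: 2 5,7,3',4'-tetra-O-benzyl-(+)-catechin
Product: 3 8-bromo-5,7,3',4'-tetra-O-benzyl-(+)-catechin
Conditions: NBS (1.0 equiv), CH2Cl2, −78 °C to rt
Reagents that add atoms: N-bromosuccinimide, O=C1CCC(=O)N1Br
Why: Electrophilic aromatic bromination should occur at C8 (between O1 and 7-OBn), the less hindered activated position of ring A; the bromide later blocks C8 so that only C6 can couple.

Step 3
Reactants: 3 8-bromo-5,7,3',4'-tetra-O-benzyl-(+)-catechin
Product: 4 8-bromo-3,5,7,3',4'-penta-O-benzyl-(+)-catechin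
Conditions: NaH, BnBr, n-Bu4NI (cat.), DMF, 0 °C to rt
Reagents that add atoms: benzyl bromide, BrCc1ccccc1
Why: Williamson etherification of the secondary alkoxide masks the 3-OH that must stay free of gallate in the target; configuration is retained.

Step 4
Reactants: 5 (−)-epicatechin
Product: 6 5,7,3',4'-tetra-O-benzyl-(−)-epicatechin
Conditions: BnBr (4.4 equiv), K2CO3, DMF, 0 °C to rt
Reagents that add atoms: benzyl bromide, BrCc1ccccc1
Why: Williamson etherification of the phenols only, as in step 1.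

Step 5
Reactants: 6 5,7,3',4'-tetra-O-benzyl-(−)-epicatechin
Product: 7 4β-(2-ethoxyethoxy)-5,7,3',4'-tetra-O-benzyl-(−)-epicatechin (2,3-cis-3,4-trans)
Conditions: DDQ (2 equiv), 2-ethoxyethanol (5 equiv), CH2Cl2, rt
Reagents that add atoms: 2-ethoxyethanol, CCOCCO
Why: DDQ abstracts hydride from C4 (benzylic to ring A) and the cation is trapped by the alcohol anti to the 3-OH in a benzylic oxidative etherification; the C4 configuration is re-set in step 7.

Step 6
Reactants: 7 4β-(2-ethoxyethoxy)-5,7,3',4'-tetra-O-benzyl-(−)-epicatechin; 8 3,4,5-tris(benzyloxy)benzoic acid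
Product: 9 4β-(2-ethoxyethoxy)-5,7,3',4'-tetra-O-benzyl-(−)-epicatechin 3-O-[3,4,5-tris(benzyloxy)benzoate]
Conditions: DCC, DMAP, CH2Cl2, rt
Reagents that add atoms: none
Why: Steglich esterification of the axial 3-OH installs the middle gallate early and gives a participating 3-O-acyl group for step 7.

Step 7
Reactants: 9 the 3-O-galloyl C4 electrophile; 4 8-bromo-3,5,7,3',4'-penta-O-benzyl-(+)-catechin (3 equiv, excess recovered)
Product: 10 [5,7,3',4'-tetra-O-benzyl-3-O-(3,4,5-tri-O-benzylgalloyl)epicatechin]-(4β→6)-[8-bromo-3,5,7,3',4'-penta-O-benzylcatechin]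
Conditions: Me3SiOTf (0.5 equiv), CH2Cl2, −78 °C
Reagents that add atoms: none
Why: Lewis-acid ionisation gives the C4 cation, bridged on the α face by the 3-O-acyl carbonyl, so that C6 of 4 (the only free ring A position) attacks from the β face in a Friedel–Crafts alkylation and sets C4 of the middle unit 3,4-trans (4β).

Step 8
Reactants: 2 5,7,3',4'-tetra-O-benzyl-(+)-catechin
Product: 11 5,7,3',4'-tetra-O-benzyl-(+)-catechin 3-O-methanesulfonate
Conditions: MsCl, Et3N, CH2Cl2, 0 °C
Reagents that add atoms: methanesulfonyl chloride, CS(=O)(=O)Cl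
Why: O-sulfonylation of the only free hydroxyl turns the equatorial C3–O bond into a leaving group with retention.

Step 9
Reactants: 11 5,7,3',4'-tetra-O-benzyl-(+)-catechin 3-O-methanesulfonate
Product: 12 4-hydroxy-5,7,3',4'-tetra-O-benzyl-(+)-catechin 3-O-methanesulfonate (C4 epimers, both usable)
Conditions: DDQ (2 equiv), H2O, CH2Cl2, rt
Reagents that add atoms: water, O
Why: DDQ benzylic oxidation at C4 with capture of the cation by water, as in step 5; the new C4 center is destroyed in step 10, so its configuration does not matter.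

Step 10
Reactants: 12 4-hydroxy-5,7,3',4'-tetra-O-benzyl-(+)-catechin 3-O-methanesulfonate
Product: 13 (2S,3S)-4,6-bis(benzyloxy)-2-[3,4-bis(benzyloxy)phenyl]-2,3-dihydro-1-benzofuran-3-carbaldehyde (2,3-trans)
Conditions: Et3Al (2.2 equiv), CH2Cl2, −78 °C; cold Rochelle-salt quench; used at once
Reagents that add atoms: none
Why: Organoaluminium-promoted semipinacol rearrangement of a 2-mesyloxy alcohol: the C4–C4a bond, anti-periplanar to the equatorial mesylate, migrates to C3 with inversion while the C4 aluminium alkoxide collapses to the formyl group, which contracts ring C and should give the 2,3-trans aldehyde stereospecifically with C2 untouched.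

Step 11
Reactants: 13 the trans-dihydrobenzofuran-3-carbaldehyde (1.5 equiv, added slowly); 10 the 4β→6 dimer
Product: 16 [5,7,3',4'-tetra-O-benzylepicatechin]-(4β→8)-[5,7,3',4'-tetra-O-benzyl-3-O-(3,4,5-tri-O-benzylgalloyl)epicatechin]-(4β→6)-[8-bromo-3,5,7,3',4'-penta-O-benzylcatechin], via silyloxycarbenium triflate 14 (not isolated), via 3-silyloxyflavan-4-ylium triflate 15 (not isolated)
Conditions: Me3SiOTf (0.3 equiv), 4 Å molecular sieves, CH2Cl2, −78 °C; NaHCO3 quench
Reagents that add atoms: none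
Why: Proposed new method: Me3SiOTf silylates the formyl oxygen of 13 to give oxocarbenium 14, and the σ-bond from the ring carbon to C2 (O1- and aryl-substituted, hence a good migrating group) shifts to the formyl carbon with retention at C2, which turns the five-membered O1–C2–C(ring)–C4a–C8a ring into the six-membered ring C (formyl carbon = new C3, old ring carbon = new C4) and leaves cation 15, stabilised at C4 by O1 and 5-OBn (ortho) and 7-OBn (para); C8 of the middle unit of 10 then adds in a Friedel–Crafts step and the released proton cleaves the 3-O-silyl ether, which returns Me3SiOTf. The closest known reaction types are the acid-catalysed aldehyde–ketone rearrangement (1,2-carbon shift to an activated formyl carbon), the Meinwald-type epoxide-to-aldehyde ring contraction run in reverse, and the Lewis-acid coupling of 4-alkoxyflavan-3-ol electrophiles with flavan nucleophiles, which passes through the same kind of C4 cation. Ring C is not closed by a cyclisation but by a one-carbon ring expansion (Wagner–Meerwein 1,2-alkyl shift that forms C2–C3). C2 is inherited from (+)-catechin; C3 is set in the shift, because the peri 5-OBn group keeps the silylated oxygen in the exo rotamer (eclipsing H on the ring carbon), the only rotamer in which the migrating bond is aligned with the empty orbital, and this rotamer delivers the C3–O bond axial and cis to the equatorial C2 aryl group; C4 is set by attack of the nucleophile anti to that axial 3-silyloxy group (3,4-trans, 4β). The step needs migration of C2 in preference to hydride or to the ring A carbon C4a, secured by the rotamer control just named and by the stability of 15 (aryl bridging is reversible), and it needs attack by C8 of the middle unit, secured by the C8 bromide of the bottom unit, the absence of free hydroxyl groups in 10 and the usual C8 over C6 preference.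

Step 12
Reactants: 16 the trimer with free top 3-OH; 8 3,4,5-tris(benzyloxy)benzoic acid
Product: 17 [5,7,3',4'-tetra-O-benzyl-3-O-(3,4,5-tri-O-benzylgalloyl)epicatechin]-(4β→8)-[5,7,3',4'-tetra-O-benzyl-3-O-(3,4,5-tri-O-benzylgalloyl)epicatechin]-(4β→6)-[8-bromo-3,5,7,3',4'-penta-O-benzylcatechin]
Conditions: DCC, DMAP, CH2Cl2, rt
Reagents that add atoms: none
Why: Steglich esterification of the single free (axial) hydroxyl; no stereocenter is touched.

Step 13
Reactants: 17 the fully protected trimer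
Product: 18 epicatechin 3-O-gallate-(4β→8)-epicatechin 3-O-gallate-(4β→6)-catechin (target)
Conditions: H2 (1 atm), Pd(OH)2/C, Et3N (1.1 equiv), THF/MeOH/H2O, rt
Reagents that add atoms: none
Why: Hydrogenolysis should cleave all 19 benzyl ethers and the aryl C–Br bond while the gallate esters, the C2–O1 bonds and the interflavan bonds stay intact.

**Compound list**

1 | (+)-catechin | O[C@H]1Cc2c(O)cc(O)cc2O[C@@H]1c1ccc(O)c(O)c1 | starting material
2 | 5,7,3',4'-tetra-O-benzyl-(+)-catechin | O[C@H]1Cc2c(OCc9ccccc9)cc(OCc9ccccc9)cc2O[C@@H]1c7ccc(OCc9ccccc9)c(OCc9ccccc9)c7 | intermediate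
3 | 8-bromo-5,7,3',4'-tetra-O-benzyl-(+)-catechin | O[C@H]1Cc2c(OCc9ccccc9)cc(OCc9ccccc9)c(Br)c2O[C@@H]1c7ccc(OCc9ccccc9)c(OCc9ccccc9)c7 | intermediate
4 | 8-bromo-3,5,7,3',4'-penta-O-benzyl-(+)-catechin | C(c9ccccc9)O[C@H]1Cc2c(OCc9ccccc9)cc(OCc9ccccc9)c(Br)c2O[C@@H]1c7ccc(OCc9ccccc9)c(OCc9ccccc9)c7 | intermediate
5 | (−)-epicatechin | O[C@@H]1Cc2c(O)cc(O)cc2O[C@@H]1c1ccc(O)c(O)c1 | starting material
6 | 5,7,3',4'-tetra-O-benzyl-(−)-epicatechin | O[C@@H]1Cc2c(OCc9ccccc9)cc(OCc9ccccc9)cc2O[C@@H]1c7ccc(OCc9ccccc9)c(OCc9ccccc9)c7 | intermediate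
7 | 4β-(2-ethoxyethoxy)-5,7,3',4'-tetra-O-benzyl-(−)-epicatechin | O[C@@H]1[C@@H](OCCOCC)c2c(OCc9ccccc9)cc(OCc9ccccc9)cc2O[C@@H]1c7ccc(OCc9ccccc9)c(OCc9ccccc9)c7 | intermediate
8 | 3,4,5-tris(benzyloxy)benzoic acid | OC(=O)c1cc(OCc9ccccc9)c(OCc9ccccc9)c(OCc9ccccc9)c1 | starting material
9 | 4β-(2-ethoxyethoxy)-5,7,3',4'-tetra-O-benzyl-(−)-epicatechin 3-O-[3,4,5-tris(benzyloxy)benzoate] | O=C(O[C@@H]1[C@@H](OCCOCC)c2c(OCc9ccccc9)cc(OCc9ccccc9)cc2O[C@@H]1c7ccc(OCc9ccccc9)c(OCc9ccccc9)c7)c8cc(OCc9ccccc9)c(OCc9ccccc9)c(OCc9ccccc9)c8 | intermediate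
10 | [tetra-O-benzyl-3-O-(tri-O-benzylgalloyl)epicatechin]-(4β→6)-[8-bromo-penta-O-benzylcatechin] | c1c(OCc9ccccc9)cc(OCc9ccccc9)c2c1O[C@H](c7ccc(OCc9ccccc9)c(OCc9ccccc9)c7)[C@H](OC(=O)c8cc(OCc9ccccc9)c(OCc9ccccc9)c(OCc9ccccc9)c8)[C@H]2c3c(OCc9ccccc9)c(Br)c4c(c3OCc9ccccc9)C[C@H](OCc9ccccc9)[C@@H](c7ccc(OCc9ccccc9)c(OCc9ccccc9)c7)O4 | intermediate
11 | 5,7,3',4'-tetra-O-benzyl-(+)-catechin 3-O-methanesulfonate | CS(=O)(=O)O[C@H]1Cc2c(OCc9ccccc9)cc(OCc9ccccc9)cc2O[C@@H]1c7ccc(OCc9ccccc9)c(OCc9ccccc9)c7 | intermediate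
12 | 4-hydroxy-5,7,3',4'-tetra-O-benzyl-(+)-catechin 3-O-methanesulfonate (C4 epimers) | CS(=O)(=O)O[C@H]1C(O)c2c(OCc9ccccc9)cc(OCc9ccccc9)cc2O[C@@H]1c7ccc(OCc9ccccc9)c(OCc9ccccc9)c7 | intermediate
13 | (2S,3S)-4,6-bis(benzyloxy)-2-[3,4-bis(benzyloxy)phenyl]-2,3-dihydro-1-benzofuran-3-carbaldehyde | O=C[C@H]1c2c(OCc9ccccc9)cc(OCc9ccccc9)cc2O[C@@H]1c7ccc(OCc9ccccc9)c(OCc9ccccc9)c7 | intermediate
14 | O-trimethylsilyl oxocarbenium triflate of 13 (not isolated) | C[Si](C)(C)[O+]=C[C@H]1c2c(OCc9ccccc9)cc(OCc9ccccc9)cc2O[C@@H]1c7ccc(OCc9ccccc9)c(OCc9ccccc9)c7.[O-]S(=O)(=O)C(F)(F)F | intermediate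
15 | (2R,3R)-5,7-bis(benzyloxy)-2-[3,4-bis(benzyloxy)phenyl]-3-(trimethylsilyloxy)chroman-4-ylium triflate (not isolated) | C[Si](C)(C)O[C@@H]1[CH+]c2c(OCc9ccccc9)cc(OCc9ccccc9)cc2O[C@@H]1c7ccc(OCc9ccccc9)c(OCc9ccccc9)c7.[O-]S(=O)(=O)C(F)(F)F | intermediate
16 | [tetra-O-benzylepicatechin]-(4β→8)-[tetra-O-benzyl-3-O-(tri-O-benzylgalloyl)epicatechin]-(4β→6)-[8-bromo-penta-O-benzylcatechin] | O[C@@H]1[C@@H](c2c(OCc9ccccc9)cc(OCc9ccccc9)c3c2O[C@H](c7ccc(OCc9ccccc9)c(OCc9ccccc9)c7)[C@H](OC(=O)c8cc(OCc9ccccc9)c(OCc9ccccc9)c(OCc9ccccc9)c8)[C@H]3c4c(OCc9ccccc9)c(Br)c5c(c4OCc9ccccc9)C[C@H](OCc9ccccc9)[C@@H](c7ccc(OCc9ccccc9)c(OCc9ccccc9)c7)O5)c2c(OCc9ccccc9)cc(OCc9ccccc9)cc2O[C@@H]1c7ccc(OCc9ccccc9)c(OCc9ccccc9)c7 | intermediate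
17 | [tetra-O-benzyl-3-O-(tri-O-benzylgalloyl)epicatechin]-(4β→8)-[tetra-O-benzyl-3-O-(tri-O-benzylgalloyl)epicatechin]-(4β→6)-[8-bromo-penta-O-benzylcatechin] | O=C(O[C@@H]1[C@@H](c2c(OCc9ccccc9)cc(OCc9ccccc9)c3c2O[C@H](c7ccc(OCc9ccccc9)c(OCc9ccccc9)c7)[C@H](OC(=O)c8cc(OCc9ccccc9)c(OCc9ccccc9)c(OCc9ccccc9)c8)[C@H]3c4c(OCc9ccccc9)c(Br)c5c(c4OCc9ccccc9)C[C@H](OCc9ccccc9)[C@@H](c7ccc(OCc9ccccc9)c(OCc9ccccc9)c7)O5)c2c(OCc9ccccc9)cc(OCc9ccccc9)cc2O[C@@H]1c7ccc(OCc9ccccc9)c(OCc9ccccc9)c7)c8cc(OCc9ccccc9)c(OCc9ccccc9)c(OCc9ccccc9)c8 | intermediate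
18 | epicatechin 3-O-gallate-(4β→8)-epicatechin 3-O-gallate-(4β→6)-catechin | O=C(O[C@@H]1[C@@H](c2c(O)cc(O)c3c2O[C@H](c2ccc(O)c(O)c2)[C@H](OC(=O)c2cc(O)c(O)c(O)c2)[C@H]3c2c(O)cc3c(c2O)C[C@H](O)[C@@H](c2ccc(O)c(O)c2)O3)c2c(O)cc(O)cc2O[C@@H]1c1ccc(O)c(O)c1)c1cc(O)c(O)c(O)c1 | target

**Summary**

Total steps: 13. Longest linear sequence: 7 steps (1 → 2 → 11 → 12 → 13 → 16 → 17 → 18; the epicatechin and bottom-unit branches are equally long).

**Steps most likely to fail**

Step 11 (proposed new method). The activated formyl group may take a 1,2-hydride shift from the ring carbon instead of the C2 shift, followed by loss of the C2 proton and aromatisation to a benzofuran. The C2–C(ring) bond may break fully to an open oxocarbenium/enol ether pair, which would erase the C2 configuration. The nucleophile may add directly to the activated formyl carbon. Fallback with known chemistry, setting out from 9 and 10 and rejoining at 17: the classical C4-cation coupling, in which 9 is ionised with Me3SiOTf (cat.) in CH2Cl2 at −78 °C in the presence of 10. Acyl participation and attack by C8 of the middle unit should give 17 directly, which also makes step 12 unnecessary. No new compound is needed.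

Step 10. The freshly formed α-aryl aldehyde may react further with the organoaluminium reagent (ethyl transfer, epimerisation or ring opening by β-elimination of the phenoxide) before it is quenched. Fallback, setting out from 12 and rejoining at 13: a reductive semipinacol variant in which 12 is treated with i-Bu2AlH and then Et3Al at −78 °C, so that the aldehyde is reduced as it forms. This should give [(2S,3R)-4,6-bis(benzyloxy)-2-[3,4-bis(benzyloxy)phenyl]-2,3-dihydro-1-benzofuran-3-yl]methanol F1, which is oxidised with Dess–Martin periodinane (NaHCO3, CH2Cl2) to 13 just before step 11.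

Step 9. Hydride abstraction at C4 may be slow next to the electron-withdrawing mesylate, and the 4-hydroxy product may ionise and self-condense or be over-oxidised to the ketone. Fallback, setting out from 2 and rejoining at 13 (it bypasses 11 and 12): a Wolff ring contraction. Dess–Martin oxidation of 2 should give (2R)-5,7-bis(benzyloxy)-2-[3,4-bis(benzyloxy)phenyl]chroman-3-one F2. Kinetic enolisation at C4 (LiN(SiMe3)2, −78 °C), trifluoroacetylation (CF3CO2CH2CF3) and diazo transfer (MsN3, Et3N) should give the 4-diazo derivative (2R)-5,7-bis(benzyloxy)-2-[3,4-bis(benzyloxy)phenyl]-4-diazochroman-3-one F3. Photolysis (350 nm) in MeOH should bring about the Wolff rearrangement, with C2 migrating with retention and the ketene trapped by methanol; equilibration with NaOMe should then give methyl (2S,3S)-4,6-bis(benzyloxy)-2-[3,4-bis(benzyloxy)phenyl]-2,3-dihydro-1-benzofuran-3-carboxylate F4. Reduction with i-Bu2AlH in CH2Cl2 at −78 °C should give 13.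

Further compounds
F0 | step 11 | none | none
F1 | step 10 | [(2S,3R)-4,6-bis(benzyloxy)-2-[3,4-bis(benzyloxy)phenyl]-2,3-dihydro-1-benzofuran-3-yl]methanol | OC[C@H]1c2c(OCc9ccccc9)cc(OCc9ccccc9)cc2O[C@@H]1c7ccc(OCc9ccccc9)c(OCc9ccccc9)c7
F2 | step 9 | (2R)-5,7-bis(benzyloxy)-2-[3,4-bis(benzyloxy)phenyl]chroman-3-one | O=C1Cc2c(OCc9ccccc9)cc(OCc9ccccc9)cc2O[C@@H]1c7ccc(OCc9ccccc9)c(OCc9ccccc9)c7
F3 | step 9 | (2R)-5,7-bis(benzyloxy)-2-[3,4-bis(benzyloxy)phenyl]-4-diazochroman-3-one | O=C1C(=[N+]=[N-])c2c(OCc9ccccc9)cc(OCc9ccccc9)cc2O[C@@H]1c7ccc(OCc9ccccc9)c(OCc9ccccc9)c7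
F4 | step 9 | methyl (2S,3S)-4,6-bis(benzyloxy)-2-[3,4-bis(benzyloxy)phenyl]-2,3-dihydro-1-benzofuran-3-carboxylate | COC(=O)[C@H]1c2c(OCc9ccccc9)cc(OCc9ccccc9)cc2O[C@@H]1c7ccc(OCc9ccccc9)c(OCc9ccccc9)c7
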